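Abbreviations and ring labels: TBS = tert-butyldimethylsilyl. Ring A is the phloroglucinol ring (C4a–C8a). Ring C is the pyranone (O1, C2, C3, C4, C4a, C8a). Ring B is the 4-hydroxyphenyl group on C2. Ring D is the phenol ring bonded to C3, which is also the β-aryl ring of the chalcone. Ring E is the resorcinol ring on the chalcone carbonyl.

## Analysis of the target

1. The target is a C–C linked flavanone–chalcone dimer. It is a 5,7,4'-trihydroxyflavanone (rings A, C, B) whose C3 is bonded to the carbon ortho to the phenol of ring D, and ring D belongs to an (E)-2',4',4-trihydroxychalcone (enone plus ring E).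
2. There are two stereocentres, the neighbours C2 and C3 of ring C. The SMILES reads as (2R,3S), with rings B and D trans (diequatorial), and C2 has the opposite spatial arrangement to the common (2S)-flavanones, so the chiral pool gives no help.
3. The two centres are labile in different ways. C3–H lies between C4=O and ring D and enolises easily, which is harmless because trans is the thermodynamic arrangement. O1–C2 is a β-aryloxy ketone and a 4-hydroxybenzyl aryl ether, and it can open by retro-oxa-Michael reaction or quinone methide formation to an achiral enone, which erases both centres.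
4. The absolute configuration therefore rests on C2 alone. C2 must be set in an irreversible step, and everything afterwards must avoid strong base and strong acid.
5. Other sensitive groups are the enone (reduction, nucleophiles, cyclisation with its own 2'-OH), the ring D phenol (1,5 to C4=O, prone to hemiketal and benzofuran formation in strong acid) and six oxidisable phenols.
6. The hardest bond is C2–C3. It joins two tertiary benzylic carbons surrounded by three aryl rings, and ring D is ortho-substituted.
7. The feature that invites the chosen move is this: O1–C2(H)–ring B is simply a 4-hydroxybenzyl ether of the ring A oxygen O1, and C3 carries an aryl donor (ring D) and an acyl acceptor (C4=O), which is the substitution pattern of a donor/acceptor carbene.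
8. Read this way, C2–C3 is the bond that a carbene at C3 forms by inserting into a benzylic ether C–H bond. That one event closes ring C and creates both stereocentres from an open, achiral precursor.

## Retrosynthetic reasoning

**15 ⇒ 14 (six O–Si bonds).** All six phenols are masked as TBS ethers. Silicon comes off with buffered fluoride at or below neutral pH, the only window in which the O1–C2 bond, the enone and the ring D phenol/C4 ketone pair are all safe. Silicon on oxygen also places no C–H bond next to oxygen, which matters in the key step.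

**14 ⇒ 13 (configuration at C3 only).** The trans compound 14 is the thermodynamic epimer of the cis compound 13 and is reached through the enol. The key step therefore has to control only C2, and its kinetic cis/trans outcome does not matter.

**13 ⇒ 12 (C2–C3, opening of ring C).**
- Cutting O1–C2 leads back to the reversible oxa-Michael closure.
- Cutting C3–C4 leaves the crowded C2–C3 bond and both stereocentres to be made in an open chain.
- Cutting C2–C3 removes ring C and both stereocentres together and gives the achiral α-aryl-α-diazoketone 12. In 12, C2 and ring B are present as what looks like a protecting group on O1.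
- In the forward direction, the metal carbene generated from 12 has to select one of the two enantiotopic benzylic hydrogens and insert irreversibly.

**12 ⇒ 7 + 11 (diazo carbon to ring D).** This cut divides the molecule into two halves of similar size. The complete chalcone arrives finished in 11, so no C–C bond formation and no base-mediated condensation is needed once the stereocentres exist. The forward reaction is a palladium-catalysed arylation of the diazo C–H bond of 7 with retention of the diazo group. It avoids any free enolate next to the Michael acceptor of 11.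

**7 ⇒ 5 ⇒ 2 + 4 ⇒ 1 and 3.** The diazo group of 7 comes from the methyl ketone 5 by activation and diazo transfer. The O1–CH2 bond of 5 is made from the one free, chelated phenol of 2 and the benzylic alcohol 4 under neutral conditions. Compound 2 results from selective bis-silylation of 1, and 4 from reduction of 3.

**11 ⇒ 10 ⇒ 8 + 9.** The enone C=C is cut by aldol condensation logic. The iodine of 9 already marks the ring D carbon that becomes bonded to C3. Condensing the free phenols and then silylating once is shorter than any protect-first sequence.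

## Alternatives that were turned down

**Alternative 1:** the textbook route, which cuts C2–C3 and O1–C2 together.
- Forward key step: Knoevenagel condensation of the 2'-hydroxydeoxybenzoin A1 with 4-(methoxymethoxy)benzaldehyde A2 (piperidine, heat), followed by spontaneous 6-endo oxa-Michael closure to the trans-2,3-diarylchromanone A3. A Heck reaction and deprotection would follow.
- Reason for rejection: the ring closure is the microscopic reverse of the racemisation pathway. It is reversible, runs under thermodynamic control and passes through an achiral enone.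
- The α-aryl group twists that enone and removes the two-point binding on which bifunctional catalysts rely with activated chalcones.
- A3 would therefore be racemic, and a single enantiomer would come only from a late resolution that discards half the material.
- A1 also needs four differentiated phenols, and several hot or basic steps would follow ring formation.

**Alternative 2:** the biomimetic route, which cuts C3–ring D and O1–C2.
- Forward key step: one-electron oxidation of naringenin chalcone A4 and isoliquiritigenin A5, radical cross-coupling of Cα of A4 with C3 of the phenol ring of A5 to give the quinone methide A6, and closure by a ring A hydroxyl.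
- Reason for rejection: in step count it cannot be beaten, but the two 4-hydroxycinnamoyl-type phenols have nearly equal oxidation potentials.
- Each radical has several reactive sites (O, C3, Cα), so homo- and cross-dimers of several linkage types must form together.
- A6 can also close through the ring D phenol to a dihydrobenzofuran, and A4 cyclises on its own to the flavanone.
- Nothing in the step is chiral, so the outcome would be a racemate as a minor component of a complex mixture.

**Alternative 3:** dearomatisation of a flat heterocycle, which adds H2 across C2=C3.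
- Forward key step: Suzuki coupling at C3 of the 3-iodoflavone A7 gives the 2,3-diarylchromone A8. Enantioselective hydrogenation then gives the cis-chromanone, which is epimerised at C3.
- Reason for rejection: C2=C3 of A8 is a tetrasubstituted, push–pull (vinylogous ester) alkene carrying two aryl groups, one of them ortho-substituted. It offers poor binding and low reactivity, and the C4 ketone competes for reduction.
- The chalcone enone would be reduced first, so it has to be masked as an acetal and built after the stereocentres exist.
- Protection, iodination, preparation of the boron partner, a hindered coupling and the late enone construction together make the route longer than the chosen one.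

Key step: step 8

Assumption: the absolute sense of induction of the dirhodium catalyst on this substrate cannot be derived with certainty. The route is written with Rh2(S-PTAD)4. If this catalyst leads to the (2S) series, the commercially available Rh2(R-PTAD)4 is used instead and nothing else changes.

## Route

Step 1
Reactants: 1 2',4',6'-trihydroxyacetophenone
Product: 2 1-[2-hydroxy-4,6-bis(tert-butyldimethylsilyloxy)phenyl]ethan-1-one
Conditions: TBSCl (2.1 equiv), imidazole, DMF, 0 °C → rt
Reagents that add atoms: tert-butyldimethylsilyl chloride, CC(C)(C)[Si](C)(C)Cl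
Why: Phenol silylation; the 4-OH and one of the two equivalent ortho OH groups react, while the last OH is locked in a strong hydrogen bond to the acetyl C=O and is shielded, so the reaction should stop at the bis-ether.

Step 2
Reactants: 3 4-(tert-butyldimethylsilyloxy)benzaldehyde
Product: 4 [4-(tert-butyldimethylsilyloxy)phenyl]methanol
Conditions: NaBH4, MeOH, 0 °C
Reagents that add atoms: none
Why: Borohydride reduction of an aromatic aldehyde; short contact at 0 °C leaves the aryl silyl ether intact.

Step 3
Reactants: 2 1-[2-hydroxy-4,6-bis(tert-butyldimethylsilyloxy)phenyl]ethan-1-one; 4 [4-(tert-butyldimethylsilyloxy)phenyl]methanol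
Product: 5 1-[2,4-bis(tert-butyldimethylsilyloxy)-6-{[4-(tert-butyldimethylsilyloxy)phenyl]methoxy}phenyl]ethan-1-one
Conditions: PPh3, DIAD, THF, 0 °C → rt
Reagents that add atoms: none
Why: Mitsunobu etherification of a phenol with a primary benzylic alcohol; the neutral medium avoids the silyl migration and cleavage that a carbonate-mediated alkylation would cause. This step installs the future O1–C2–ring B unit.

Step 4
Reactants: 5 1-[2,4-bis(tert-butyldimethylsilyloxy)-6-{[4-(tert-butyldimethylsilyloxy)phenyl]methoxy}phenyl]ethan-1-one
Product: 7 2-diazo-1-[2,4-bis(tert-butyldimethylsilyloxy)-6-{[4-(tert-butyldimethylsilyloxy)phenyl]methoxy}phenyl]ethan-1-one, via 1-[2,4-bis(tert-butyldimethylsilyloxy)-6-{[4-(tert-butyldimethylsilyloxy)phenyl]methoxy}phenyl]-4,4,4-trifluorobutane-1,3-dione 6 (not isolated)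
Conditions: LiHMDS, THF, −78 °C, then CF3CO2CH2CF3, dilute HCl quench; crude 6, MsN3, Et3N, H2O (1 equiv), MeCN, rt
Reagents that add atoms: methanesulfonyl azide, CS(=O)(=O)N=[N+]=[N-] (the N2 unit of 7); 2,2,2-trifluoroethyl trifluoroacetate, O=C(OCC(F)(F)F)C(F)(F)F (the CF3CO group of 6 only)
Why: Detrifluoroacetylative diazo transfer; the kinetic lithium enolate of the methyl ketone is trifluoroacetylated, and the activated 1,3-diketone accepts the diazo group from the sulfonyl azide with loss of the trifluoroacetyl group. This is the standard way to turn a methyl ketone into an acyldiazomethane, and the only strong base is used at −78 °C.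

Step 5
Reactants: 8 2',4'-dihydroxyacetophenone; 9 4-hydroxy-3-iodobenzaldehyde
Product: 10 (E)-1-(2,4-dihydroxyphenyl)-3-(4-hydroxy-3-iodophenyl)prop-2-en-1-one
Conditions: HCl (1.25 M in EtOH), rt
Reagents that add atoms: none
Why: Acid-catalysed Claisen–Schmidt condensation; in acid the phenols stay neutral, so the aldehyde is not deactivated as a phenoxide, and dehydration of the aldol gives the conjugated (E)-enone as the thermodynamic isomer.

Step 6
Reactants: 10 (E)-1-(2,4-dihydroxyphenyl)-3-(4-hydroxy-3-iodophenyl)prop-2-en-1-one
Product: 11 (E)-1-[2,4-bis(tert-butyldimethylsilyloxy)phenyl]-3-[4-(tert-butyldimethylsilyloxy)-3-iodophenyl]prop-2-en-1-one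
Conditions: TBSOTf (3.6 equiv), 2,6-lutidine, CH2Cl2, 0 °C → rt
Reagents that add atoms: tert-butyldimethylsilyl trifluoromethanesulfonate, CC(C)(C)[Si](C)(C)OS(=O)(=O)C(F)(F)F
Why: Exhaustive silylation; the triflate is reactive enough for the chelated 2'-OH, and the chalcone has no enolisable position that could be silylated.

Step 7
Reactants: 7 2-diazo-1-[2,4-bis(tert-butyldimethylsilyloxy)-6-{[4-(tert-butyldimethylsilyloxy)phenyl]methoxy}phenyl]ethan-1-one; 11 (E)-1-[2,4-bis(tert-butyldimethylsilyloxy)phenyl]-3-[4-(tert-butyldimethylsilyloxy)-3-iodophenyl]prop-2-en-1-one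
Product: 12 2-diazo-1-[2,4-bis(tert-butyldimethylsilyloxy)-6-{[4-(tert-butyldimethylsilyloxy)phenyl]methoxy}phenyl]-2-[2-(tert-butyldimethylsilyloxy)-5-{(E)-3-[2,4-bis(tert-butyldimethylsilyloxy)phenyl]-3-oxoprop-1-en-1-yl}phenyl]ethan-1-one
Conditions: Pd(PPh3)4 (5 mol %), Ag2CO3 (0.5 equiv), Et3N, toluene, rt, dark
Reagents that add atoms: none
Why: Palladium-catalysed deprotonative cross-coupling of an aryl iodide with the C–H bond of an acyldiazomethane, a known route to α-aryl-α-diazoketones that keeps the diazo group at room temperature. No enolate is formed, so the Michael acceptor of 11 is not attacked, and a Heck reaction on the β-aryl enone is too slow at this temperature.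

Step 8
Reactants: 12 2-diazo-1-[2,4-bis(tert-butyldimethylsilyloxy)-6-{[4-(tert-butyldimethylsilyloxy)phenyl]methoxy}phenyl]-2-[2-(tert-butyldimethylsilyloxy)-5-{(E)-3-[2,4-bis(tert-butyldimethylsilyloxy)phenyl]-3-oxoprop-1-en-1-yl}phenyl]ethan-1-one
Product: 14 (2R,3S)-trans-hexa-O-TBS flavanone–chalcone [(2R,3S)-5,7-bis(TBSO)-2-[4-(TBSO)phenyl]-3-[2-(TBSO)-5-{(E)-3-[2,4-bis(TBSO)phenyl]-3-oxoprop-1-en-1-yl}phenyl]chroman-4-one], via the (2R,3R)-cis epimer 13 (not isolated)
Conditions: Rh2(S-PTAD)4 (1 mol %), toluene (0.01 M, slow addition of 12), 0 °C → rt; then Et3N (0.2 equiv), rt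
Reagents that add atoms: none
Why: Rh2(S-PTAD)4 expels N2 from 12 and gives a rhodium-bound donor/acceptor carbene at the future C3, stabilised by ring D and flanked by the aroyl group. The carbene carbon inserts through a concerted, asynchronous, hydride-transfer-like three-centre transition state into one C–H bond of the O–CH2–aryl group, which forms C2–C3 and closes ring C as a six-membered ring (1,6-insertion; ring atoms C3, C4, C4a, C8a, O1, C2). The closest known reactions are the chiral rhodium(II) carboxylate catalysed insertion of 1-(2-alkoxyphenyl)-2-diazoalkan-1-ones to cis-2,3-disubstituted chroman-4-ones and the insertion of aryldiazoacetates into ortho-benzyloxy groups to cis-2-aryl-2,3-dihydrobenzofurans; phthalimido amino acid catalysts of the PTAD type are those established for α-aryl-α-diazoketones. C2 is set by the catalyst, whose chiral pocket selects one of the two enantiotopic benzylic hydrogens, and insertion goes with retention at that carbon. C3 is first set by the open face of the carbene in the cyclic transition state (cis, 13, expected as the kinetic product) and is then corrected by the substrate: triethylamine equilibrates C3 through the enolate, and the equatorial ring B at C2 drives ring D into the equatorial, trans position of 14. Site selectivity is secured by design, since the ether CH2 is the only C–H bond that is both activated (α to oxygen, benzylic, para-siloxy donor) and within reach; the oxygens at C5 and on ring D carry silicon and not carbon, so no 1,5-insertion is possible. Chemoselectivity against the enone holds because a bulky electrophilic donor/acceptor carbene does not add to an electron-poor trans-disubstituted alkene and high dilution suppresses bimolecular paths; attack of the weakly basic aryl ether oxygen (oxonium ylide, Stevens shift) is the main competitor.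

Step 9
Reactants: 14 (2R,3S)-trans-hexa-O-TBS flavanone–chalcone
Product: 15 target, (2R,3S)-3-{5-[(E)-3-(2,4-dihydroxyphenyl)-3-oxoprop-1-en-1-yl]-2-hydroxyphenyl}-5,7-dihydroxy-2-(4-hydroxyphenyl)chroman-4-one
Conditions: Et3N·3HF (excess), THF, 0 °C → rt
Reagents that add atoms: none
Why: Fluoride cleavage of aryl silyl ethers in a weakly acidic buffer; no phenoxide builds up, so neither 1,6-elimination at O1–C2 nor retro-oxa-Michael opening is triggered. The medium is also too mild for dehydration of the ring D phenol onto C4=O or for cyclisation of the chalcone.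

## Compound list

1 | 2',4',6'-trihydroxyacetophenone | CC(=O)c1c(O)cc(O)cc1O | starting material
2 | 1-[2-hydroxy-4,6-bis(TBSO)phenyl]ethan-1-one | CC(=O)c1c(O)cc(O[Si](C)(C)C(C)(C)C)cc1O[Si](C)(C)C(C)(C)C | intermediate
3 | 4-(TBSO)benzaldehyde | O=Cc1ccc(O[Si](C)(C)C(C)(C)C)cc1 | starting material
4 | [4-(TBSO)phenyl]methanol | OCc1ccc(O[Si](C)(C)C(C)(C)C)cc1 | intermediate
5 | 1-[2,4-bis(TBSO)-6-{[4-(TBSO)phenyl]methoxy}phenyl]ethan-1-one | CC(=O)c1c(OCc2ccc(O[Si](C)(C)C(C)(C)C)cc2)cc(O[Si](C)(C)C(C)(C)C)cc1O[Si](C)(C)C(C)(C)C | intermediate
6 | 1-[2,4-bis(TBSO)-6-{[4-(TBSO)phenyl]methoxy}phenyl]-4,4,4-trifluorobutane-1,3-dione | O=C(CC(=O)C(F)(F)F)c1c(OCc2ccc(O[Si](C)(C)C(C)(C)C)cc2)cc(O[Si](C)(C)C(C)(C)C)cc1O[Si](C)(C)C(C)(C)C | intermediate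
7 | 2-diazo-1-[2,4-bis(TBSO)-6-{[4-(TBSO)phenyl]methoxy}phenyl]ethan-1-one | [N-]=[N+]=CC(=O)c1c(OCc2ccc(O[Si](C)(C)C(C)(C)C)cc2)cc(O[Si](C)(C)C(C)(C)C)cc1O[Si](C)(C)C(C)(C)C | intermediate
8 | 2',4'-dihydroxyacetophenone | CC(=O)c1ccc(O)cc1O | starting material
9 | 4-hydroxy-3-iodobenzaldehyde | O=Cc1ccc(O)c(I)c1 | starting material
10 | (E)-1-(2,4-dihydroxyphenyl)-3-(4-hydroxy-3-iodophenyl)prop-2-en-1-one | O=C(/C=C/c1ccc(O)c(I)c1)c1ccc(O)cc1O | intermediate
11 | (E)-1-[2,4-bis(TBSO)phenyl]-3-[4-(TBSO)-3-iodophenyl]prop-2-en-1-one | O=C(/C=C/c1ccc(O[Si](C)(C)C(C)(C)C)c(I)c1)c1ccc(O[Si](C)(C)C(C)(C)C)cc1O[Si](C)(C)C(C)(C)C | intermediate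
12 | α-aryl-α-diazoketone (hexa-TBS, E-enone) | O=C(/C=C/c1ccc(O[Si](C)(C)C(C)(C)C)c(C(=[N+]=[N-])C(=O)c2c(OCc3ccc(O[Si](C)(C)C(C)(C)C)cc3)cc(O[Si](C)(C)C(C)(C)C)cc2O[Si](C)(C)C(C)(C)C)c1)c1ccc(O[Si](C)(C)C(C)(C)C)cc1O[Si](C)(C)C(C)(C)C | intermediate
13 | (2R,3R)-cis-hexa-O-TBS flavanone–chalcone | O=C(/C=C/c1ccc(O[Si](C)(C)C(C)(C)C)c([C@H]2C(=O)c3c(O[Si](C)(C)C(C)(C)C)cc(O[Si](C)(C)C(C)(C)C)cc3O[C@H]2c2ccc(O[Si](C)(C)C(C)(C)C)cc2)c1)c1ccc(O[Si](C)(C)C(C)(C)C)cc1O[Si](C)(C)C(C)(C)C | intermediate
14 | (2R,3S)-trans-hexa-O-TBS flavanone–chalcone | O=C(/C=C/c1ccc(O[Si](C)(C)C(C)(C)C)c([C@@H]2C(=O)c3c(O[Si](C)(C)C(C)(C)C)cc(O[Si](C)(C)C(C)(C)C)cc3O[C@H]2c2ccc(O[Si](C)(C)C(C)(C)C)cc2)c1)c1ccc(O[Si](C)(C)C(C)(C)C)cc1O[Si](C)(C)C(C)(C)C | intermediate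
15 | CNP0272156.1, (2R,3S)-3-{5-[(E)-3-(2,4-dihydroxyphenyl)-3-oxoprop-1-en-1-yl]-2-hydroxyphenyl}-5,7-dihydroxy-2-(4-hydroxyphenyl)chroman-4-one | O=C(/C=C/c1ccc(O)c([C@@H]2C(=O)c3c(O)cc(O)cc3O[C@H]2c2ccc(O)cc2)c1)c1ccc(O)cc1O | target

## Step count and risk

Total: 9 steps. Longest linear sequence: 6 steps (1 → 3 → 4 → 7 → 8 → 9; the branch that starts with step 2 is equally long).

**Step 8 (key step).**
- The most likely failure is diversion of the carbene by the lone pair of the ether oxygen, giving a five-membered oxonium ylide and a 1,2-shift of the electron-rich benzyl group.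
- Second is poor discrimination between the two enantiotopic benzylic hydrogens, because the 2,6-disubstituted aroyl group is twisted and may hold the CH2 group far from the chiral wall of the catalyst.
- Third is partial ring opening during the amine equilibration, which would erode the enantiomeric purity.
- The fallback separates the two tasks and uses catalytic asymmetric conjugate addition for C2. It sets out from 11 and returns at 14.
  - Purchased 5,7-dihydroxychromone F1 is silylated to 5,7-bis(TBSO)chromone F2.
  - A rhodium/chiral diene catalysed 1,4-addition of purchased 4-(TBSO)phenylboronic acid F3 in the base-free hydroxorhodium mode gives the (R)-flavanone F4.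
  - Soft enolisation (TMSOTf, Et3N) gives the trimethylsilyl enol ether F5 without β-elimination.
  - Palladium-catalysed arylation of F5 with 11 through the tin enolate (Bu3SnF) forms the C3–ring D bond anti to ring B and gives 14.

**Step 7.**
- The iodide of 11 is flanked by a bulky OTBS group. Slow oxidative addition or slow palladation of the diazo C–H bond would let palladium decompose the diazo compound with loss of N2.
- The fallback makes the same bond at the ketone oxidation level and introduces nitrogen afterwards. It sets out from 5 and 11 and returns at 12.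
  - Compound 5 is converted (TMSOTf, Et3N) into the trimethylsilyl enol ether F6.
  - F6 is arylated with 11 under palladium catalysis with Bu3SnF (no free enolate, so no Michael addition) to the deoxybenzoin F7.
  - Regitz diazo transfer (4-acetamidobenzenesulfonyl azide, DBU, dilute, 0 °C) gives 12. The hindered diaryl-substituted enolate should be trapped irreversibly by the azide faster than it adds reversibly to the β-aryl enone.

**Step 9.**
- Once the ring B phenol is free, any local basicity of the fluoride medium can trigger 1,6-elimination at O1–C2 and loss of configuration.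
- Incomplete cleavage of six silyl groups would also give mixtures.
- The fallback never lets a phenoxide accumulate and releases the phenols at neutral pH. It sets out from 14 and returns at 15.
  - Desilylative acetylation (Ac2O with catalytic fluoride, each phenoxide trapped as it forms) gives the hexaacetate F8, a robust compound that can be purified and checked for enantiomeric purity.
  - Neutral methanolysis of the aryl acetates (NH4OAc, aqueous MeOH, rt) gives 15.

**Step 5.**
- Condensation of two free polyphenols may be slow. Under prolonged acid the 2'-hydroxychalcone may cyclise to the flavanone, or the electron-rich rings may be alkylated.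
- The fallback replaces the thermodynamic condensation by a directed aldol of pre-silylated partners. It sets out from 8 and 9 and returns at 11.
  - Compound 9 is silylated to 4-(TBSO)-3-iodobenzaldehyde F9, and 8 to 1-[2,4-bis(TBSO)phenyl]ethan-1-one F10.
  - The lithium enolate of F10 (LiHMDS, −78 °C) adds to F9 to give the racemic β-hydroxyketone F11.
  - Mesylation and elimination (MsCl, Et3N) give the (E)-enone 11.

## Further compounds

F1 | step 8 | 5,7-dihydroxychromone (purchased) | O=c1ccoc2cc(O)cc(O)c12
F2 | step 8 | 5,7-bis(TBSO)chromone | O=c1ccoc2cc(O[Si](C)(C)C(C)(C)C)cc(O[Si](C)(C)C(C)(C)C)c12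
F3 | step 8 | 4-(TBSO)phenylboronic acid (purchased) | OB(O)c1ccc(O[Si](C)(C)C(C)(C)C)cc1
F4 | step 8 | (R)-5,7-bis(TBSO)-2-[4-(TBSO)phenyl]chroman-4-one | O=C1C[C@H](c2ccc(O[Si](C)(C)C(C)(C)C)cc2)Oc2cc(O[Si](C)(C)C(C)(C)C)cc(O[Si](C)(C)C(C)(C)C)c12
F5 | step 8 | (R)-5,7-bis(TBSO)-2-[4-(TBSO)phenyl]-4-(trimethylsilyloxy)-2H-chromene | C[Si](C)(C)OC1=C[C@H](c2ccc(O[Si](C)(C)C(C)(C)C)cc2)Oc2cc(O[Si](C)(C)C(C)(C)C)cc(O[Si](C)(C)C(C)(C)C)c12
F6 | step 7 | trimethylsilyl enol ether of 5 | C=C(O[Si](C)(C)C)c1c(OCc2ccc(O[Si](C)(C)C(C)(C)C)cc2)cc(O[Si](C)(C)C(C)(C)C)cc1O[Si](C)(C)C(C)(C)C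
F7 | step 7 | deoxybenzoin (hexa-TBS, E-enone) | O=C(/C=C/c1ccc(O[Si](C)(C)C(C)(C)C)c(CC(=O)c2c(OCc3ccc(O[Si](C)(C)C(C)(C)C)cc3)cc(O[Si](C)(C)C(C)(C)C)cc2O[Si](C)(C)C(C)(C)C)c1)c1ccc(O[Si](C)(C)C(C)(C)C)cc1O[Si](C)(C)C(C)(C)C
F8 | step 9 | (2R,3S)-hexaacetate of 15 | O=C(/C=C/c1ccc(OC(C)=O)c([C@@H]2C(=O)c3c(OC(C)=O)cc(OC(C)=O)cc3O[C@H]2c2ccc(OC(C)=O)cc2)c1)c1ccc(OC(C)=O)cc1OC(C)=O
F9 | step 5 | 4-(TBSO)-3-iodobenzaldehyde | O=Cc1ccc(O[Si](C)(C)C(C)(C)C)c(I)c1
F10 | step 5 | 1-[2,4-bis(TBSO)phenyl]ethan-1-one | CC(=O)c1ccc(O[Si](C)(C)C(C)(C)C)cc1O[Si](C)(C)C(C)(C)C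
F11 | step 5 | 1-[2,4-bis(TBSO)phenyl]-3-hydroxy-3-[4-(TBSO)-3-iodophenyl]propan-1-one (racemic) | O=C(CC(O)c1ccc(O[Si](C)(C)C(C)(C)C)c(I)c1)c1ccc(O[Si](C)(C)C(C)(C)C)cc1O[Si](C)(C)C(C)(C)C
A1 | alternative 1 | 2-[5-bromo-2-(methoxymethoxy)phenyl]-1-[2-hydroxy-4,6-bis(methoxymethoxy)phenyl]ethan-1-one | O=C(Cc1cc(Br)ccc1OCOC)c1c(O)cc(OCOC)cc1OCOC
A2 | alternative 1 | 4-(methoxymethoxy)benzaldehyde | COCOc1ccc(C=O)cc1
A3 | alternative 1 | trans-3-[5-bromo-2-(methoxymethoxy)phenyl]-5,7-bis(methoxymethoxy)-2-[4-(methoxymethoxy)phenyl]chroman-4-one (racemate, one enantiomer drawn) | COCOc1ccc(Br)cc1[C@@H]1C(=O)c2c(OCOC)cc(OCOC)cc2O[C@H]1c1ccc(OCOC)cc1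
A4 | alternative 2 | naringenin chalcone | O=C(/C=C/c1ccc(O)cc1)c1c(O)cc(O)cc1O
A5 | alternative 2 | isoliquiritigenin | O=C(/C=C/c1ccc(O)cc1)c1ccc(O)cc1O
A6 | alternative 2 | cross-coupled para-quinone methide (racemic) | O=C1C=CC(=CC(C(=O)c2c(O)cc(O)cc2O)c2cc(/C=C/C(=O)c3ccc(O)cc3O)ccc2O)C=C1
A7 | alternative 3 | 5,7-bis(benzyloxy)-2-[4-(benzyloxy)phenyl]-3-iodochromen-4-one | O=c1c(I)c(-c2ccc(OCc3ccccc3)cc2)oc2cc(OCc3ccccc3)cc(OCc3ccccc3)c12
A8 | alternative 3 | 5,7-bis(benzyloxy)-2-[4-(benzyloxy)phenyl]-3-[2-(benzyloxy)-5-(1,3-dioxolan-2-yl)phenyl]chromen-4-one | O=c1c(-c2cc(C3OCCO3)ccc2OCc2ccccc2)c(-c2ccc(OCc3ccccc3)cc2)oc2cc(OCc3ccccc3)cc(OCc3ccccc3)c12
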